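In the delta run at 5 °C, substrate and target still added up to 92.9% at 144 h. Zeta, the very flask asked about, had fallen to 66.0% at 72.0 h.

common to all: substrate 0.015 M; free catalyst 0.2 mol%

| flask | reagent | temperature | remark | time |
|---|---|---|---|---|
| zeta | 1.5 equiv | 20 °C | the very flask that is asked about, followed so far |  |
| delta | 1.5 equiv | 5 °C | run made earlier |  |
| flask | 1.50 equiv | 20 °C |  | 5.0 d |

| run | time / h | target / % | substrate / % |
|---|---|---|---|
| zeta | 6.00 | 12.3 | 88.7 |
| zeta | 12.0 | 20.6 | 78.6 |
| zeta | 30.0 | 43.1 | 49.9 |
| zeta | 72.0 | 53.1 | 12.9 |
| delta | 12.0 | 5.2 | 97.2 |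
| delta | 25.0 | 11.1 | 89.4 |
| delta | 60.0 | 24.7 | 74.2 |
| delta | 144 | 53.8 | 39.1 |

(each reading ± 1 percentage point)

- south-east: at 5.0 d take out 90% of the target then present, then wait 10 d
- north-east: at 5.0 d add reagent, 50.0% of the amount charged, then wait 10 d
- north-west: change nothing and wait 10 d more
- north: at 5.0 d raise the temperature by 10 K, then wait 10 d
- east: at 5.0 d add free catalyst, 50.0% of the amount charged, then wait 10 d

* target, in percent of the substrate first charged, at 5.0 d
* the option that brings most further target ("none" if no option brings more than 2 percentage points) (south-east / north-east / north-west / north / east / none)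
* target present, with what was taken out counted in, in percent of the substrate first charged, after north-west
* target present, with what was taken out counted in, in percent of the substrate first charged, after north

- target that was removed still counts
- the numbers in the tables scatter with a standard deviation of 1 percentage point
- additions bring no volume worth counting

I called D the part of the charge missing from substrate plus target. I took the loss constant κ to be the rise of D between two readings divided by the area under the target curve between them, a pseudo-first-order constant. From 30.0 h to 72.0 h in zeta it came to 0.0134 h⁻¹.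

Target then follows from a balance over the last stretch, with a the last reading, e the asked time, S substrate and P target:

P_e = P_a + S_a − S_e − κ·Δt·(P_a + P_e)/2

Continuing the first-order fall of substrate gave S_e = 2.75%. With Δt = 48.0 h, I got

P_e = 35.0%

But was κ constant? The earlier window in zeta, 12.0 h to 30.0 h, gave 0.0108 h⁻¹, which is lower. That early value carries an uncertainty of about 0.00349 h⁻¹, so the rise is a hint and no proof. Still, the hint pointed upward, so I extended the line through the two windows to the middle of the last stretch:

κ = 0.0172 h⁻¹, so P_e = 29.3%

I committed to this lower figure. For the options, I assumed that D does not return, so new target had to come from S_e, 2.75% against the margin of 2 percentage points, while target left standing had a life 1/κ of 58.1 h, shorter than the wait of 10 d. I therefore expected none to pay.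

The forecast said 37% (33% to 41%), best none, 2.1% after north-west and 0.1% after north: “From 72 to 120 h, 53 decays to about 29, and the last substrate adds about 8, giving about 37%.” My figure lay below its range.

The flask gave 29.4%, best none, 5.94% after north-west and 1.54% after north.

    substrate + free catalyst → catalyst intermediate A (k = 2100 M⁻¹ h⁻¹, Ea = 40.0 kJ mol⁻¹)
    catalyst intermediate A → catalyst intermediate B (k = 170 h⁻¹, Ea = 68.0 kJ mol⁻¹)
    reagent + catalyst intermediate B → catalyst intermediate C (k = 1.30 × 10⁵ M⁻¹ h⁻¹, Ea = 48.0 kJ mol⁻¹)
    catalyst intermediate C → released group + catalyst intermediate D (k = 31.0 h⁻¹, Ea = 72.0 kJ mol⁻¹)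
    catalyst intermediate D ⇌ free catalyst + target (K = 0.0430 M, k = 28.0 h⁻¹, Ea = 72.0 kJ mol⁻¹, ΔH = −29.0 kJ mol⁻¹)
    target + free catalyst ⇌ isomer of the product + free catalyst, rate k6*[free catalyst]*[target] forward; the back reaction follows from the equilibrium constant (K = 1.80, k = 410 M⁻¹ h⁻¹, Ea = 51.0 kJ mol⁻¹, ΔH = −37.0 kJ mol⁻¹)
    crystals ⇌ released group, rate k7*(cs7 - [released group]) while solid is left; crystals form when [released group] > cs7 (solubility = 0.890 mM, k = 2.10 h⁻¹)
    free catalyst + target → free catalyst + over-reaction product (k = 440 M⁻¹ h⁻¹, Ea = 66.0 kJ mol⁻¹)
    (constants at 20 °C)

From the zeta reading at 72.0 h to the asked flask at 120 h, the last stretch read κ = 0.0180 h⁻¹. For the neighbour, read at 50 h with amounts and temperature held, I took the same balance from the zeta reading at 30.0 h. The line through the windows gave κ = 0.0124 h⁻¹, and with its substrate at 27.5%, target came to 53.5%. It held 53.8%. Free catalyst stood at 54.5% of the catalyst charged in that neighbour at 50.0 h and at 88.7% in the asked flask at 120 h.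

The runs stem from a simulated flask on assumed constants; scatter was added.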